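**Retrosynthetic overview**

1. Numbering (isochromene): O2, C1H2, C3 (dienyl), C4, C4a, C5 (Cl), C6 (C=O), C7 (CH3, OH), C8 (OH), C8a (acetyl); pyran ring = O2/C1/C8a/C4a/C4/C3, carbocycle = C4a/C5/C6/C7/C8/C8a.
2. Enabling feature: inside the carbocycle C8a is the α-carbon of the acetyl ketone and, through C4a=C5, the γ-carbon of the C6 ketone, while C8 carries the β-hydroxyl. This is an aldol retron with a doubly acidified C8a–H, so the carbocycle is cut at C8–C8a to the monocyclic pyran keto aldehyde 27, whose only ring-relevant stereocentre is C7.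
3. Pyran ring: gold-catalysed 6-endo closure of the C1 hydroxyl onto C3 of the hydroxy chloro-dienynone 24. Compound 24 is the Stork–Danheiser product of acetylide 22 and a temporary dihydropyranone 21 (ring oxygen on C6), which allows unambiguous chlorination of C5 and fixes the C4a=C5 geometry; the ring oxygen thus moves from C6 to C3.
4. Building blocks: dibromotriene 5 (side chain, from (S)-2-methylbutan-1-ol), Weinreb amide 16 (C1, C8a, C4a and the masked acetyl group, from ethyl (S)-3-hydroxybutanoate), alkyne 10 (C5–C8 with the C7 stereocentre, from methyl (R)-2-methylglycidate).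
5. Ring order: temporary dihydropyranone (step 13, opened in step 15), then pyran ring (step 16), then carbocycle (step 19, last).

Key step: step 19

Remark: methyl (R)-2-methylglycidate (6) is assumed to be purchased in enantiopure form.
Remark: the two stereocentres inherited from 11 (C8a and the carbinol carbon of the masked acetyl group) are sacrificial; the carbinol is oxidised in step 18 and C8a is re-set in step 19, so their configuration (drawn as carried) is inconsequential.
Remark: TBS = tert-butyldimethylsilyl, TES = triethylsilyl; intermediates are described with the atom numbers of the target.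

**Route**

Step 1
Reactants: 1 (S)-2-methylbutan-1-ol
Product: 3 (S,E)-2,4-dimethylhex-2-enal, via (S)-2-methylbutanal 2 (not isolated)
Conditions: TEMPO (cat.), PhI(OAc)2, CH2Cl2, rt; then Ph3P=C(CH3)CHO, 40 °C
Reagents that add atoms: 2-(triphenylphosphoranylidene)propanal, CC(C=O)=P(c1ccccc1)(c1ccccc1)c1ccccc1
Why: Non-basic TEMPO oxidation should leave the α-stereocentre intact, and the stabilised ylide olefinates the aldehyde in a Wittig reaction with E selectivity.

Step 2
Reactants: 3 (S,E)-2,4-dimethylhex-2-enal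
Product: 4 (2E,4E,6S)-4,6-dimethylocta-2,4-dienal
Conditions: Ph3P=CHCHO, toluene, 80 °C
Reagents that add atoms: (triphenylphosphoranylidene)acetaldehyde, O=CC=P(c1ccccc1)(c1ccccc1)c1ccccc1
Why: Two-carbon Wittig homologation with a stabilised formyl ylide should give the new double bond with E geometry.

Step 3
Reactants: 4 (2E,4E,6S)-4,6-dimethylocta-2,4-dienal
Product: 5 (3E,5E,7S)-1,1-dibromo-5,7-dimethylnona-1,3,5-triene
Conditions: CBr4, PPh3, Zn, CH2Cl2, 0 °C to rt
Reagents that add atoms: carbon tetrabromide, BrC(Br)(Br)Br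
Why: First stage of the Corey–Fuchs sequence (dibromo-olefination of an aldehyde), which stores the future C4≡C3 alkyne in a non-volatile form.

Step 4
Reactants: 6 methyl (R)-2-methyloxirane-2-carboxylate
Product: 7 methyl (R)-2,3-dihydroxy-2-methylpropanoate
Conditions: H2O, HClO4 (cat.), THF, 0 °C to rt
Reagents that add atoms: water, O
Why: Acid-catalysed epoxide hydrolysis in which water attacks the unsubstituted CH2 (the ester-bearing carbon is deactivated and hindered), so the C–O bond at the future C7 is untouched and its configuration is retained.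

Step 5
Reactants: 7 methyl (R)-2,3-dihydroxy-2-methylpropanoate
Product: 8 methyl (R)-2,3-bis(TBSO)-2-methylpropanoate
Conditions: TBSOTf (2.5 equiv), 2,6-lutidine, CH2Cl2, 0 °C to rt
Reagents that add atoms: tert-butyldimethylsilyl triflate, CC(C)(C)[Si](C)(C)OS(=O)(=O)C(F)(F)F
Why: Silyl triflate silylation protects both the primary and the tertiary hydroxyl in one operation.

Step 6
Reactants: 8 methyl (R)-2,3-bis(TBSO)-2-methylpropanoate
Product: 9 (R)-2,3-bis(TBSO)-2-methylpropanal
Conditions: i-Bu2AlH, CH2Cl2, −78 °C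
Reagents that add atoms: none
Why: Partial reduction of a hindered α-silyloxy ester, whose tetrahedral aluminium intermediate is stable at −78 °C and collapses to the non-enolisable aldehyde on work-up.

Step 7
Reactants: 9 (R)-2,3-bis(TBSO)-2-methylpropanal
Product: 10 (S)-3,4-bis(TBSO)-3-methylbut-1-yne
Conditions: Ohira–Bestmann reagent, K2CO3, MeOH, 0 °C to rt
Reagents that add atoms: dimethyl (1-diazo-2-oxopropyl)phosphonate, CC(=O)C(=[N+]=[N-])P(=O)(OC)OC
Why: Seyferth–Gilbert homologation of an aldehyde with a quaternary α-carbon, which cannot epimerise (the descriptor changes only through the priority rules).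

Step 8
Reactants: 11 ethyl (S)-3-hydroxybutanoate
Product: 13 ethyl (2S,3S)-3-hydroxy-2-(hydroxymethyl)butanoate, via ester dianion 12 (not isolated)
Conditions: LiN(i-Pr)2 (2.2 equiv), THF, −50 to −20 °C; CH2O (gas), −78 °C; aq. NH4Cl
Reagents that add atoms: formaldehyde, C=O
Why: Fráter–Seebach reaction of the chelated dianion with formaldehyde, in which the electrophile enters anti to the methyl group of the lithium chelate (both centres are sacrificial).

Step 9
Reactants: 13 ethyl (2S,3S)-3-hydroxy-2-(hydroxymethyl)butanoate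
Product: 14 ethyl (2S,3S)-3-hydroxy-2-[(triethylsilyloxy)methyl]butanoate
Conditions: TESCl (1.05 equiv), imidazole, CH2Cl2, −20 °C
Reagents that add atoms: chlorotriethylsilane, CC[Si](CC)(CC)Cl
Why: Sterically controlled silylation of the primary hydroxyl in the presence of the secondary one.

Step 10
Reactants: 14 ethyl (2S,3S)-3-hydroxy-2-[(triethylsilyloxy)methyl]butanoate
Product: 15 ethyl (2S,3S)-3-(TBSO)-2-[(TESO)methyl]butanoate
Conditions: TBSOTf, 2,6-lutidine, CH2Cl2, −78 to 0 °C
Reagents that add atoms: tert-butyldimethylsilyl triflate, CC(C)(C)[Si](C)(C)OS(=O)(=O)C(F)(F)F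
Why: Silylation of the secondary hydroxyl gives two silyl ethers of clearly different lability (primary TES, secondary TBS).

Step 11
Reactants: 15 ethyl (2S,3S)-3-(TBSO)-2-[(TESO)methyl]butanoate
Product: 16 (2S,3S)-3-(TBSO)-N-methoxy-N-methyl-2-[(TESO)methyl]butanamide
Conditions: MeNHOMe·HCl, i-PrMgCl, THF, −20 to 0 °C
Reagents that add atoms: N,O-dimethylhydroxylamine hydrochloride, CNOC.Cl
Why: Direct ester-to-Weinreb-amide conversion with the magnesium amide, mild enough for the β-silyloxy groups.

Step 12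
Reactants: 10 (S)-3,4-bis(TBSO)-3-methylbut-1-yne; 16 (2S,3S)-3-(TBSO)-N-methoxy-N-methyl-2-[(TESO)methyl]butanamide
Product: 18 (2S,6S)-6,7-bis(TBSO)-2-[(S)-1-(TBSO)ethyl]-6-methyl-1-(TESO)hept-4-yn-3-one, via lithium acetylide 17 (not isolated)
Conditions: n-BuLi, THF, −78 °C; then 16, −78 to 0 °C; aq. NH4Cl
Reagents that add atoms: none
Why: Acylation of a lithium acetylide by a Weinreb amide, whose chelated tetrahedral intermediate prevents over-addition; this forms the C4a–C5 bond.

Step 13
Reactants: 18 (2S,6S)-6,7-bis(TBSO)-2-[(S)-1-(TBSO)ethyl]-6-methyl-1-(TESO)hept-4-yn-3-one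
Product: 20 (S)-6-[(R)-1,2-bis(TBSO)propan-2-yl]-3-[(S)-1-(TBSO)ethyl]-2,3-dihydro-4H-pyran-4-one, via hydroxy ynone 19 (not isolated)
Conditions: PPTS, MeOH–CH2Cl2, 0 °C; then AgOTf (10 mol %), CH2Cl2, rt
Reagents that add atoms: none
Why: Mild acidic methanolysis should remove only the primary TES ether, and the silver-activated ynone then closes by 6-endo-dig oxa-Michael addition to the dihydropyranone (temporary ring, oxygen on C6).

Step 14
Reactants: 20 (S)-6-[(R)-1,2-bis(TBSO)propan-2-yl]-3-[(S)-1-(TBSO)ethyl]-2,3-dihydro-4H-pyran-4-one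
Product: 21 (S)-6-[(R)-1,2-bis(TBSO)propan-2-yl]-5-chloro-3-[(S)-1-(TBSO)ethyl]-2,3-dihydro-4H-pyran-4-one
Conditions: NCS, CH2Cl2, 0 °C to rt
Reagents that add atoms: N-chlorosuccinimide, O=C1CCC(=O)N1Cl
Why: Electrophilic α-chlorination of a vinylogous ester at its only nucleophilic carbon, C5, before the dienol ether of the target exists (where C4 would compete).

Step 15
Reactants: 5 (3E,5E,7S)-1,1-dibromo-5,7-dimethylnona-1,3,5-triene; 21 (S)-6-[(R)-1,2-bis(TBSO)propan-2-yl]-5-chloro-3-[(S)-1-(TBSO)ethyl]-2,3-dihydro-4H-pyran-4-one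
Product: 24 (2R,4Z,8E,10E,12S)-1,2-bis(TBSO)-4-chloro-5-[(2S,3S)-3-(TBSO)-1-hydroxybutan-2-yl]-2,10,12-trimethyltetradeca-4,8,10-trien-6-yn-3-one, via lithium dienynide 22 (not isolated), via tertiary alcohol adduct 23 (not isolated)
Conditions: 5, n-BuLi (2 equiv), THF, −78 to 0 °C; 21 (precomplexed with anhydrous CeCl3), −78 °C; then 0.5 M aq. HCl, THF, 0 °C
Reagents that add atoms: water, O
Why: The second Corey–Fuchs stage gives the acetylide, which adds 1,2 to the C4a carbonyl; acid then effects the Stork–Danheiser transposition (ionisation, water capture at the oxocarbenium carbon C6, hemiketal opening), which frees the former ring oxygen as the C1 hydroxyl and, because C6 and C8a were ring members, leaves the ketone syn to C8a, while the carbinol centre of 23 is lost again.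

Step 16
Reactants: 24 (2R,4Z,8E,10E,12S)-1,2-bis(TBSO)-4-chloro-5-[(2S,3S)-3-(TBSO)-1-hydroxybutan-2-yl]-2,10,12-trimethyltetradeca-4,8,10-trien-6-yn-3-one
Product: 25 tris-TBS pyran: 3,4-dihydro-2H-pyran with the (1E,3E,5S)-3,5-dimethylhepta-1,3-dienyl group on C3, (S)-1-(TBSO)ethyl on C8a and the exocyclic chain C4a=C5(Cl)–C6(=O)–C7(CH3)(OTBS)–C8H2OTBS (7R; ketone syn to C8a)
Conditions: Ph3PAuCl (5 mol %), AgSbF6 (5 mol %), NaHCO3, CH2Cl2–MeCN, 0 °C to rt
Reagents that add atoms: none
Why: Gold-catalysed hydroalkoxylation in which the C1 hydroxyl adds 6-endo-dig to C3, the δ-carbon of the chloro-dienynone, to give the 4-alkylidene-dihydropyran; the ketone lies anti to the alkyne and cannot compete.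

Step 17
Reactants: 25 tris-TBS pyran
Product: 26 pyran triol: as 25 with free hydroxyls at C7, C8 and the 1-hydroxyethyl group on C8a
Conditions: HF·pyridine, pyridine, THF, 0 °C to rt
Reagents that add atoms: none
Why: Buffered fluoride cleavage of all three silyl ethers under conditions too weakly acidic to protonate the push–pull dienol ether.

Step 18
Reactants: 26 pyran triol
Product: 27 pyran keto aldehyde: 3,4-dihydro-2H-pyran with the dienyl group on C3, acetyl and H on C8a, and the exocyclic chain C4a=C5(Cl)–C6(=O)–C7(CH3)(OH)–C8HO (7R; ketone syn to C8a)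
Conditions: IBX (3 equiv), DMSO, rt; aqueous work-up, crude product used at once
Reagents that add atoms: none
Why: IBX should oxidise the secondary alcohol to the methyl ketone and the primary alcohol to the aldehyde, leave the tertiary alcohol alone and not cleave the 1,2-diol.

Step 19
Reactants: 27 pyran keto aldehyde
Product: 29 target CNP0307047.1 (7R,8R,8aS), via magnesium enolate 28 (not isolated)
Conditions: MgBr2·OEt2 (2 equiv), Et3N (3 equiv), CH2Cl2, −40 to 0 °C; pH 7 buffer
Reagents that add atoms: none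
Why: MgBr2/Et3N soft-enolises the doubly activated C8a–H (α to the acetyl carbonyl, γ to the C6 ketone through C4a=C5) to magnesium enolate 28, whose carbon C8a adds to the tethered C8 aldehyde; the closest known reaction type is the chelation-controlled intramolecular aldol addition of a magnesium enolate of a 1,3-dicarbonyl-type ketone to an aldehyde. The carbocycle closes in the 6-(enolexo)-exo-trig mode, allowed by Baldwin's rules for enolates, and since C4a=C5(Cl)–C6=O is already in place the full chromophore of the target results without further steps. C8 is controlled by a closed chair-like (Zimmerman–Traxler-type) array in which magnesium bridges the enolate oxygen and the aldehyde oxygen, so the new hydroxyl should come out cis to the acetyl group. C8a is controlled by C7: the aldehyde can reach only the enolate face on which its tether lies, and the half-chair that places the small C7 hydroxyl (a third ligand for magnesium) and not the C7 methyl in the pseudo-axial site syn to the acetyl group should be favoured, so (7R) is expected to translate into (8R,8aS). The step needs C–C bond formation to outrun retro-Claisen loss of the formyl group and α-ketol shift of the α-hydroxy-β-keto aldehyde, which the high acidity of C8a–H (enolisation at −40 °C with an amine base) and the six-membered closure should secure. The geometry of C4a=C5 inherited from ring 21 (C6 syn to C8a) keeps the aldehyde within reach of C8a.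

**Compound list**

1 | (S)-2-methylbutan-1-ol | CC[C@H](C)CO | starting material
2 | (S)-2-methylbutanal (not isolated) | CC[C@H](C)C=O | intermediate
3 | (S,E)-2,4-dimethylhex-2-enal | CC[C@H](C)/C=C(C)/C=O | intermediate
4 | (2E,4E,6S)-4,6-dimethylocta-2,4-dienal | CC[C@H](C)/C=C(C)/C=C/C=O | intermediate
5 | (3E,5E,7S)-1,1-dibromo-5,7-dimethylnona-1,3,5-triene | CC[C@H](C)/C=C(C)/C=C/C=C(Br)Br | intermediate
6 | methyl (R)-2-methyloxirane-2-carboxylate | COC(=O)[C@@]1(C)CO1 | starting material
7 | methyl (R)-2,3-dihydroxy-2-methylpropanoate | COC(=O)[C@](C)(O)CO | intermediate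
8 | methyl (R)-2,3-bis(TBSO)-2-methylpropanoate | COC(=O)[C@](C)(O[Si](C)(C)C(C)(C)C)CO[Si](C)(C)C(C)(C)C | intermediate
9 | (R)-2,3-bis(TBSO)-2-methylpropanal | O=C[C@](C)(O[Si](C)(C)C(C)(C)C)CO[Si](C)(C)C(C)(C)C | intermediate
10 | (S)-3,4-bis(TBSO)-3-methylbut-1-yne | C#C[C@](C)(O[Si](C)(C)C(C)(C)C)CO[Si](C)(C)C(C)(C)C | intermediate
11 | ethyl (S)-3-hydroxybutanoate | CCOC(=O)C[C@H](C)O | starting material
12 | ester dianion: dilithium enolate alkoxide of ethyl (S)-3-hydroxybutanoate (not isolated) | CCO/C(O[Li])=C/[C@H](C)O[Li] | intermediate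
13 | ethyl (2S,3S)-3-hydroxy-2-(hydroxymethyl)butanoate | CCOC(=O)[C@@H](CO)[C@H](C)O | intermediate
14 | ethyl (2S,3S)-3-hydroxy-2-[(triethylsilyloxy)methyl]butanoate | CCOC(=O)[C@@H](CO[Si](CC)(CC)CC)[C@H](C)O | intermediate
15 | ethyl (2S,3S)-3-(TBSO)-2-[(TESO)methyl]butanoate | CCOC(=O)[C@@H](CO[Si](CC)(CC)CC)[C@H](C)O[Si](C)(C)C(C)(C)C | intermediate
16 | (2S,3S)-3-(TBSO)-N-methoxy-N-methyl-2-[(TESO)methyl]butanamide | CON(C)C(=O)[C@@H](CO[Si](CC)(CC)CC)[C@H](C)O[Si](C)(C)C(C)(C)C | intermediate
17 | lithium acetylide of 10 (not isolated) | [Li]C#C[C@](C)(O[Si](C)(C)C(C)(C)C)CO[Si](C)(C)C(C)(C)C | intermediate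
18 | (2S,6S)-6,7-bis(TBSO)-2-[(S)-1-(TBSO)ethyl]-6-methyl-1-(TESO)hept-4-yn-3-one | O=C(C#C[C@](C)(O[Si](C)(C)C(C)(C)C)CO[Si](C)(C)C(C)(C)C)[C@@H](CO[Si](CC)(CC)CC)[C@H](C)O[Si](C)(C)C(C)(C)C | intermediate
19 | hydroxy ynone: 1-hydroxy analogue of 18 (not isolated) | O=C(C#C[C@](C)(O[Si](C)(C)C(C)(C)C)CO[Si](C)(C)C(C)(C)C)[C@@H](CO)[C@H](C)O[Si](C)(C)C(C)(C)C | intermediate
20 | (S)-6-[(R)-1,2-bis(TBSO)propan-2-yl]-3-[(S)-1-(TBSO)ethyl]-2,3-dihydro-4H-pyran-4-one | O=C1C=C([C@](C)(O[Si](C)(C)C(C)(C)C)CO[Si](C)(C)C(C)(C)C)OC[C@H]1[C@H](C)O[Si](C)(C)C(C)(C)C | intermediate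
21 | 5-chloro derivative of 20 | O=C1C(Cl)=C([C@](C)(O[Si](C)(C)C(C)(C)C)CO[Si](C)(C)C(C)(C)C)OC[C@H]1[C@H](C)O[Si](C)(C)C(C)(C)C | intermediate
22 | lithium (3E,5E,7S)-5,7-dimethylnona-3,5-dien-1-yn-1-ide (not isolated) | [Li]C#C/C=C/C(C)=C/[C@@H](C)CC | intermediate
23 | tertiary alcohol adduct: 4-dienynyl-4-hydroxy derivative of 21, both epimers at the carbinol carbon (not isolated) | OC1(C#C/C=C/C(C)=C/[C@@H](C)CC)C(Cl)=C([C@](C)(O[Si](C)(C)C(C)(C)C)CO[Si](C)(C)C(C)(C)C)OC[C@H]1[C@H](C)O[Si](C)(C)C(C)(C)C | intermediate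
24 | (2R,4Z,8E,10E,12S)-1,2-bis(TBSO)-4-chloro-5-[(2S,3S)-3-(TBSO)-1-hydroxybutan-2-yl]-2,10,12-trimethyltetradeca-4,8,10-trien-6-yn-3-one | OC[C@@H]([C@H](C)O[Si](C)(C)C(C)(C)C)/C(C#C/C=C/C(C)=C/[C@@H](C)CC)=C(/Cl)C(=O)[C@](C)(O[Si](C)(C)C(C)(C)C)CO[Si](C)(C)C(C)(C)C | intermediate
25 | tris-TBS pyran (dienyl on C3; (S)-1-(TBSO)ethyl on C8a; exocyclic C4a=C5(Cl)–C6(=O)–C7(CH3)(OTBS)–C8H2OTBS, 7R, ketone syn to C8a) | CC[C@H](C)/C=C(C)/C=C/C1=C/C(=C(\Cl)C(=O)[C@](C)(O[Si](C)(C)C(C)(C)C)CO[Si](C)(C)C(C)(C)C)[C@H]([C@H](C)O[Si](C)(C)C(C)(C)C)CO1 | intermediate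
26 | pyran triol (25 without the three silyl groups) | CC[C@H](C)/C=C(C)/C=C/C1=C/C(=C(\Cl)C(=O)[C@](C)(O)CO)[C@H]([C@H](C)O)CO1 | intermediate
27 | pyran keto aldehyde (acetyl and H on C8a; exocyclic C4a=C5(Cl)–C6(=O)–C7(CH3)(OH)–C8HO, 7R) | CC[C@H](C)/C=C(C)/C=C/C1=C/C(=C(\Cl)C(=O)[C@](C)(O)C=O)[C@H](C(C)=O)CO1 | intermediate
28 | bromomagnesium enolate of the acetyl group of 27, enolate oxygen syn to C1 (not isolated) | CC[C@H](C)/C=C(C)/C=C/C1=C/C(=C(\Cl)C(=O)[C@](C)(O)C=O)C(=C(\C)O[Mg]Br)/CO1 | intermediate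
29 | CNP0307047.1 | CC[C@H](C)/C=C(C)/C=C/C1=CC2=C(Cl)C(=O)[C@](C)(O)[C@H](O)[C@@]2(C(C)=O)CO1 | target

**Step count and risks**

Total step count: 19. Longest linear sequence: 12 steps (steps 8 to 19 from ethyl (S)-3-hydroxybutanoate; equally steps 4 to 7 and 12 to 19 from the glycidate).

Steps most likely to fail:

Step 19 (key aldol). The enolate may add through an open or wrongly folded transition state, giving poor facial selectivity at C8a and C8, or base-induced retro-Claisen loss of the formyl group may outrun C–C bond formation. The fallback sets out from 27: the enolisable C8a–H is brominated (NBS, CH2Cl2, −78 °C) to the 8a-bromo keto aldehyde F1. CrCl2 (LiI cat.), THF, 0 °C then reduces the C–Br bond to a chromium enolate, which should add irreversibly to the aldehyde through a closed chelate (Reformatsky-type aldol without amine base) and return to the route at 29.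

Step 15 (addition and transposition). After the 1,2-addition, the acid-induced ionisation may partition away from hydration at the hindered C6, through water capture at the alkyne terminus (Meyer–Schuster-type enone) or loss of silyl ethers. The fallback sets out from 21 and 22: the lithium alkoxide of the adduct is trapped with Ac2O as the tertiary propargylic acetate F2. Warming in toluene (PdCl2(MeCN)2 as catalyst if needed) should effect a 1,3-acyloxy transposition of the allylic ester, which delivers the oxygen intramolecularly to C6 and gives the cyclic acylal F3. K2CO3, MeOH, 0 °C removes the acetyl group, the hemiketal opens, and the route is rejoined at 24.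

Step 18 (double oxidation). The α-hydroxy aldehyde may over-oxidise or fragment, or the ring may close prematurely and without control while both carbonyl groups are generated in one pot. The fallback is a staged oxidation from 26: selective silylation of the primary alcohol (TESCl, imidazole, −40 °C) gives the C8 TES ether F4; Dess–Martin periodinane (NaHCO3, CH2Cl2) oxidises only the secondary alcohol to the methyl ketone F5; HF·pyridine frees the primary alcohol to give the acetyl diol F6. TEMPO/PhI(OAc)2, which oxidises primary alcohols selectively under non-basic conditions, then returns to the route at 27.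

Further compounds
F1 | step 19 | 8a-bromo derivative of keto aldehyde 27 (both C8a epimers) | CC[C@H](C)/C=C(C)/C=C/C1=C/C(=C(\Cl)C(=O)[C@](C)(O)C=O)C(Br)(C(C)=O)CO1
F2 | step 15 | tertiary propargylic acetate of adduct 23 | CC(=O)OC1(C#C/C=C/C(C)=C/[C@@H](C)CC)C(Cl)=C([C@](C)(O[Si](C)(C)C(C)(C)C)CO[Si](C)(C)C(C)(C)C)OC[C@H]1[C@H](C)O[Si](C)(C)C(C)(C)C
F3 | step 15 | cyclic acylal: 6-acetoxy-5-chloro-4-dienynyl-3,6-dihydro-2H-pyran with the C7 unit on C6 | CC(=O)OC1([C@](C)(O[Si](C)(C)C(C)(C)C)CO[Si](C)(C)C(C)(C)C)OC[C@@H]([C@H](C)O[Si](C)(C)C(C)(C)C)C(C#C/C=C/C(C)=C/[C@@H](C)CC)=C1Cl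
F4 | step 18 | C8 triethylsilyl ether of triol 26 | CC[C@H](C)/C=C(C)/C=C/C1=C/C(=C(\Cl)C(=O)[C@](C)(O)CO[Si](CC)(CC)CC)[C@H]([C@H](C)O)CO1
F5 | step 18 | methyl ketone (acetyl on C8a) with C8 triethylsilyl ether | CC[C@H](C)/C=C(C)/C=C/C1=C/C(=C(\Cl)C(=O)[C@](C)(O)CO[Si](CC)(CC)CC)[C@H](C(C)=O)CO1
F6 | step 18 | acetyl diol (acetyl on C8a, free C7 and C8 hydroxyls) | CC[C@H](C)/C=C(C)/C=C/C1=C/C(=C(\Cl)C(=O)[C@](C)(O)CO)[C@H](C(C)=O)CO1
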